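**Retrosynthetic overview**

- The target is (2R)-naringenin (rings A, B, C) joined through C6 to C6' of luteolin (catechol ring D, pyranone ring E, phloroglucinol ring F). The last operations are global debenzylation and closure of ring E by 6-endo oxa-Michael addition of an o-alkynoylphenol, itself made by acyl Sonogashira coupling of a ring-D aryl alkyne.
- The strategy rests on C4 being a ketone carbon bonded to C4a of the pentasubstituted ring A, with C4a lying between the oxygen-bearing carbons C5 and C8a. The C4–C4a bond is therefore made last, by a Parham cyclisation of a C4a aryllithium onto a tethered Weinreb amide, after the C2–O1 ether already holds the stereocenter.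
- The C2–O1 bond comes from Mitsunobu inversion of an (S)-β-hydroxy Weinreb amide (Noyori hydrogenation) with a 2-bromophenol whose two ortho positions were equivalent before bromination.
- The C6–C6' biaryl bond comes from Negishi coupling of a 2,6-bis(benzyloxy)-4-silyloxyphenylzinc (lithiation between the two benzyloxy groups) with 2-bromo-4,5-bis(benzyloxy)benzaldehyde; the aldehyde is then converted into the silyl alkyne.
- Order of ring formation: biaryl A–D first, then ring C (step 12), then ring E (step 19).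

Key step: step 12

Assumption: the C6–C6' axis is drawn without configuration and is treated as freely rotating, so no axial control is attempted; methyl 2,4,6-trihydroxybenzoate replaces the free acid because the ester allows clean 2,4-dibenzylation.

**Route**

Step 1
Reactants: 1 3,5-bis(benzyloxy)phenol
Product: 2 [3,5-bis(benzyloxy)phenoxy]triisopropylsilane
Conditions: TIPSCl (1.1 equiv), imidazole (2 equiv), DMF, rt
Reagents that add atoms: triisopropylsilyl chloride, CC(C)[Si](Cl)(C(C)C)C(C)C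
Why: Imidazole-promoted silylation of a phenol; the bulky, weakly coordinating silyl ether shields C2 and C6 so that the later directed lithiation should go to C4 between the two benzyloxy groups.

Step 2
Reactants: 3 3,4-bis(benzyloxy)benzaldehyde
Product: 4 2-bromo-4,5-bis(benzyloxy)benzaldehyde
Conditions: Br2 (1.05 equiv), NaOAc, AcOH, rt
Reagents that add atoms: bromine, BrBr
Why: Electrophilic aromatic bromination at C6, the open position para to the 3-benzyloxy group, as in the bromination of veratraldehyde; acetate buffers the HBr so the benzyl ethers survive.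

Step 3
Reactants: 2 [3,5-bis(benzyloxy)phenoxy]triisopropylsilane; 4 2-bromo-4,5-bis(benzyloxy)benzaldehyde
Product: 7 4,5-bis(benzyloxy)-2-[2,6-bis(benzyloxy)-4-(triisopropylsilyloxy)phenyl]benzaldehyde, via aryllithium 5 (not isolated), via arylzinc chloride 6 (not isolated)
Conditions: 2 (1.3 equiv), n-BuLi (1.25 equiv), THF, 0 °C to rt; ZnCl2 (1.4 equiv), 0 °C to rt; then 4 (1.0 equiv), Pd2(dba)3 (1 mol %), RuPhos (4 mol %), THF, 65 °C
Reagents that add atoms: none
Why: Directed ortho-lithiation at the carbon flanked by two benzyloxy groups, transmetalation to zinc and Negishi cross-coupling; zerovalent palladium with a dialkylbiarylphosphine should join the di-ortho-substituted arylzinc to the ortho-formyl bromide, and the arylzinc does not add to the aldehyde.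

Step 4
Reactants: 7 4,5-bis(benzyloxy)-2-[2,6-bis(benzyloxy)-4-(triisopropylsilyloxy)phenyl]benzaldehyde
Product: 8 4,5-bis(benzyloxy)-2-[2,6-bis(benzyloxy)-4-hydroxyphenyl]benzaldehyde
Conditions: TBAF (1.1 equiv), THF, 0 °C; aq. NH4Cl
Reagents that add atoms: none
Why: Fluoride cleavage of an aryl silyl ether, done before any alkynylsilane is present so that no selectivity between two silyl groups is needed.

Step 5
Reactants: 8 4,5-bis(benzyloxy)-2-[2,6-bis(benzyloxy)-4-hydroxyphenyl]benzaldehyde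
Product: 9 3,5-bis(benzyloxy)-4-[4,5-bis(benzyloxy)-2-ethynylphenyl]phenol
Conditions: dimethyl (1-diazo-2-oxopropyl)phosphonate (1.5 equiv), K2CO3 (3 equiv), MeOH/THF, rt
Reagents that add atoms: dimethyl (1-diazo-2-oxopropyl)phosphonate, COP(=O)(OC)C(=[N+]=[N-])C(C)=O
Why: Ohira–Bestmann (Seyferth–Gilbert) homologation of the aldehyde to the terminal alkyne; the phenol is merely held as its phenoxide under these conditions.

Step 6
Reactants: 9 3,5-bis(benzyloxy)-4-[4,5-bis(benzyloxy)-2-ethynylphenyl]phenol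
Product: 12 3,5-bis(benzyloxy)-4-{4,5-bis(benzyloxy)-2-[(trimethylsilyl)ethynyl]phenyl}phenol, via dilithium salt 10 (not isolated), via bis-silyl ether 11 (not isolated)
Conditions: n-BuLi (2.1 equiv), THF, −78 °C; TMSCl (2.5 equiv), −78 °C to rt; 1 M aq. HCl, THF, rt
Reagents that add atoms: chlorotrimethylsilane, C[Si](C)(C)Cl
Why: Double deprotonation (phenol and alkyne C–H) and silylation at both sites, followed by selective hydrolysis of the labile aryl trimethylsilyl ether in dilute acid, which leaves the C-silyl alkyne intact.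

Step 7
Reactants: 12 3,5-bis(benzyloxy)-4-{4,5-bis(benzyloxy)-2-[(trimethylsilyl)ethynyl]phenyl}phenol
Product: 13 2-bromo-3,5-bis(benzyloxy)-4-{4,5-bis(benzyloxy)-2-[(trimethylsilyl)ethynyl]phenyl}phenol
Conditions: NBS (1.0 equiv), CH2Cl2, −78 to 0 °C, dark
Reagents that add atoms: N-bromosuccinimide, O=C1CCC(=O)N1Br
Why: Electrophilic bromination ortho to the free phenol; C2 and C6 are equivalent and are the only positions activated by three oxygen donors, so one equivalent of NBS at low temperature should give a single monobromide.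

Step 8
Reactants: 14 4'-(benzyloxy)acetophenone
Product: 15 ethyl 3-[4-(benzyloxy)phenyl]-3-oxopropanoate
Conditions: NaH (2.2 equiv), (EtO)2CO (3 equiv), THF, reflux; AcOH quench
Reagents that add atoms: diethyl carbonate, CCOC(=O)OCC
Why: Claisen-type C-acylation of the ketone enolate with diethyl carbonate, driven to completion by deprotonation of the β-keto ester.

Step 9
Reactants: 15 ethyl 3-[4-(benzyloxy)phenyl]-3-oxopropanoate
Product: 16 ethyl (3S)-3-[4-(benzyloxy)phenyl]-3-hydroxypropanoate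
Conditions: H2 (50 atm), RuCl2[(R)-BINAP] (1 mol %), EtOH, 50 °C
Reagents that add atoms: none
Why: Noyori asymmetric hydrogenation of a β-keto ester through its ruthenium chelate; the (R)-ligand delivers hydrogen in the spatial sense that gives (R)-3-hydroxybutanoate, which is the (S)-descriptor in the 3-aryl series, and ruthenium does not cleave the benzyl ether.

Step 10
Reactants: 16 ethyl (3S)-3-[4-(benzyloxy)phenyl]-3-hydroxypropanoate
Product: 17 (3S)-3-[4-(benzyloxy)phenyl]-3-hydroxy-N-methoxy-N-methylpropanamide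
Conditions: MeNH(OMe)·HCl (2.5 equiv), i-PrMgCl (5 equiv), THF, −20 to 0 °C
Reagents that add atoms: N,O-dimethylhydroxylamine hydrochloride, CNOC.Cl
Why: Weinreb amide formation by aminolysis of the ester with the chloromagnesium amide; the carbinol is held as its magnesium alkoxide and the stereocenter is not touched (a recrystallisation of 17 is planned to raise the enantiomeric purity if needed).

Step 11
Reactants: 13 2-bromo-3,5-bis(benzyloxy)-4-{4,5-bis(benzyloxy)-2-[(trimethylsilyl)ethynyl]phenyl}phenol; 17 (3S)-3-[4-(benzyloxy)phenyl]-3-hydroxy-N-methoxy-N-methylpropanamide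
Product: 18 (3R)-3-[4-(benzyloxy)phenyl]-3-(2-bromo-3,5-bis(benzyloxy)-4-{4,5-bis(benzyloxy)-2-[(trimethylsilyl)ethynyl]phenyl}phenoxy)-N-methoxy-N-methylpropanamide
Conditions: PPh3 (1.5 equiv), DIAD (1.5 equiv), toluene, 0 °C to rt
Reagents that add atoms: none
Why: Mitsunobu etherification; SN2 attack of the acidic ortho-bromophenoxide on the alkoxyphosphonium inverts the carbinol carbon and sets the (R)-configuration of the future C2, with non-polar solvent and low temperature chosen to keep the 4-benzyloxybenzylic centre on the SN2 path.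

Step 12
Reactants: 18 (3R)-3-[4-(benzyloxy)phenyl]-3-(2-bromo-3,5-bis(benzyloxy)-4-{4,5-bis(benzyloxy)-2-[(trimethylsilyl)ethynyl]phenyl}phenoxy)-N-methoxy-N-methylpropanamide
Product: 21 (2R)-5,7-bis(benzyloxy)-2-[4-(benzyloxy)phenyl]-6-{4,5-bis(benzyloxy)-2-[(trimethylsilyl)ethynyl]phenyl}chroman-4-one, via aryllithium 19 (not isolated), via lithium hemiaminal alkoxide 20 (not isolated)
Conditions: t-BuLi (2.1 equiv), THF, −95 °C then −78 °C; aq. NH4Cl at −78 °C
Reagents that add atoms: none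
Why: Bromine–lithium exchange with tert-butyllithium (the second equivalent destroys tert-butyl bromide) at the carbon flanked by two ring-A oxygens gives the aryllithium at the future C4a, which attacks the tethered amide carbonyl to form the N-methoxy-chelated tetrahedral lithium alkoxide; this cannot collapse or accept a second nucleophile and releases the C4 ketone only on aqueous work-up. This is a Parham cyclisation, the anionic intramolecular acylation of an aryllithium by a Weinreb amide, known for chroman-4-ones made from Mitsunobu-derived β-aryloxy amides. Ring C closes by a 6-exo-trig acyl substitution that forms the C4–C4a bond. No stereocenter is created: C2 was set in step 11 and meets neither acid nor an equilibrating base, so it should pass through unchanged, and the C4 hemiaminal centre of 20 is lost on work-up. The step needs exchange and ring closure to outrun deprotonation at C3, which would expel the phenoxide by E1cB; the two ortho oxygen substituents accelerate the exchange, the short tether makes acylation faster than proton transfer, and the trimethylsilyl cap leaves no acidic alkyne hydrogen.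

Step 13
Reactants: 21 (2R)-5,7-bis(benzyloxy)-2-[4-(benzyloxy)phenyl]-6-{4,5-bis(benzyloxy)-2-[(trimethylsilyl)ethynyl]phenyl}chroman-4-one
Product: 22 (2R)-5,7-bis(benzyloxy)-2-[4-(benzyloxy)phenyl]-6-[4,5-bis(benzyloxy)-2-ethynylphenyl]chroman-4-one
Conditions: AgNO3 (10 mol %), CH2Cl2/MeOH/H2O, rt, dark
Reagents that add atoms: none
Why: Silver-catalysed protiodesilylation of an alkynyl trimethylsilane under neutral conditions, chosen over carbonate or fluoride so that the flavanone cannot open by retro-oxa-Michael reaction and scramble C2.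

Step 14
Reactants: 23 methyl 2,4,6-trihydroxybenzoate
Product: 24 methyl 2,4-bis(benzyloxy)-6-hydroxybenzoate
Conditions: BnBr (2.1 equiv), K2CO3 (2.2 equiv), acetone, reflux
Reagents that add atoms: benzyl bromide, BrCc1ccccc1
Why: Williamson etherification; the hydroxyl that stays hydrogen-bonded to the ester carbonyl is the least nucleophilic and should remain free with two equivalents of benzyl bromide.

Step 15
Reactants: 24 methyl 2,4-bis(benzyloxy)-6-hydroxybenzoate
Product: 25 2,4-bis(benzyloxy)-6-hydroxybenzoic acid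
Conditions: KOH, MeOH/THF/H2O, 65 °C; then 1 M HCl, 0 °C
Reagents that add atoms: potassium hydroxide, [K+].[OH-]
Why: Saponification of the salicylate ester, with cold acidification to avoid decarboxylation of the electron-rich acid.

Step 16
Reactants: 25 2,4-bis(benzyloxy)-6-hydroxybenzoic acid
Product: 26 tert-butyldimethylsilyl 2,4-bis(benzyloxy)-6-[(tert-butyldimethylsilyl)oxy]benzoate
Conditions: TBSCl (2.5 equiv), imidazole (5 equiv), DMF, rt
Reagents that add atoms: tert-butyldimethylsilyl chloride, CC(C)(C)[Si](C)(C)Cl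
Why: Silylation of both the phenol and the carboxylic acid, as is standard for salicylic acids, to give the silyl ester needed for neutral acid chloride formation.

Step 17
Reactants: 26 tert-butyldimethylsilyl 2,4-bis(benzyloxy)-6-[(tert-butyldimethylsilyl)oxy]benzoate
Product: 27 2,4-bis(benzyloxy)-6-[(tert-butyldimethylsilyl)oxy]benzoyl chloride
Conditions: (COCl)2 (1.2 equiv), DMF (cat.), CH2Cl2, 0 °C to rt; used crude
Reagents that add atoms: oxalyl chloride, O=C(Cl)C(=O)Cl
Why: Vilsmeier-type conversion of a silyl ester into the acid chloride, which forms no HCl, so the aryl silyl ether survives and no ortho acetal group is present to cyclise onto the acyl chloride.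

Step 18
Reactants: 22 (2R)-5,7-bis(benzyloxy)-2-[4-(benzyloxy)phenyl]-6-[4,5-bis(benzyloxy)-2-ethynylphenyl]chroman-4-one; 27 2,4-bis(benzyloxy)-6-[(tert-butyldimethylsilyl)oxy]benzoyl chloride
Product: 28 (2R)-5,7-bis(benzyloxy)-2-[4-(benzyloxy)phenyl]-6-[4,5-bis(benzyloxy)-2-(3-{2,4-bis(benzyloxy)-6-[(tert-butyldimethylsilyl)oxy]phenyl}-3-oxoprop-1-yn-1-yl)phenyl]chroman-4-one
Conditions: 27 (1.3 equiv), PdCl2(PPh3)2 (3 mol %), CuI (6 mol %), Et3N (1.5 equiv), THF, rt
Reagents that add atoms: none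
Why: Acyl Sonogashira coupling of a terminal alkyne with an aroyl chloride to the ynone at room temperature, with only a slight excess of a tertiary amine, which should not deprotonate C3 of the flavanone.

Step 19
Reactants: 28 (2R)-5,7-bis(benzyloxy)-2-[4-(benzyloxy)phenyl]-6-[4,5-bis(benzyloxy)-2-(3-{2,4-bis(benzyloxy)-6-[(tert-butyldimethylsilyl)oxy]phenyl}-3-oxoprop-1-yn-1-yl)phenyl]chroman-4-one
Product: 30 (2R)-5,7-bis(benzyloxy)-2-[4-(benzyloxy)phenyl]-6-{4,5-bis(benzyloxy)-2-[5,7-bis(benzyloxy)-4-oxo-4H-chromen-2-yl]phenyl}chroman-4-one, via alkynoylphenol 29 (not isolated)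
Conditions: TBAF (1.2 equiv), AcOH (1.5 equiv), THF, 0 °C; aqueous work-up; then DMAP (20 mol %), DMF, rt
Reagents that add atoms: none
Why: Buffered fluoride cleavage of the aryl silyl ether followed by DMAP-catalysed 6-endo-dig oxa-Michael cyclisation of the o-alkynoylphenol to the chromone; the nucleophilic catalyst adds at the β-carbon, so attack at the α-carbon (5-exo, aurone) should not compete, and the weak base should leave C2 of the flavanone alone.

Step 20
Reactants: 30 (2R)-5,7-bis(benzyloxy)-2-[4-(benzyloxy)phenyl]-6-{4,5-bis(benzyloxy)-2-[5,7-bis(benzyloxy)-4-oxo-4H-chromen-2-yl]phenyl}chroman-4-one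
Product: 31 (2R)-6-[2-(5,7-dihydroxy-4-oxo-4H-chromen-2-yl)-4,5-dihydroxyphenyl]-5,7-dihydroxy-2-(4-hydroxyphenyl)chroman-4-one (CNP0168406.2)
Conditions: H2 (1 atm), 10 % Pd/C, THF/MeOH, rt, stopped at full debenzylation
Reagents that add atoms: none
Why: Catalytic hydrogenolysis of the seven aryl benzyl ethers under neutral conditions, which are cleaved well before the chromone double bond or the C2–O1 bond of the flavanone is attacked, and C2 is untouched.

**Compound list**

1 | 3,5-bis(benzyloxy)phenol | Oc1cc(OCc2ccccc2)cc(OCc2ccccc2)c1 | starting material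
2 | [3,5-bis(benzyloxy)phenoxy]triisopropylsilane | CC(C)[Si](C(C)C)(C(C)C)Oc1cc(OCc2ccccc2)cc(OCc2ccccc2)c1 | intermediate
3 | 3,4-bis(benzyloxy)benzaldehyde | O=Cc1ccc(OCc2ccccc2)c(OCc2ccccc2)c1 | starting material
4 | 2-bromo-4,5-bis(benzyloxy)benzaldehyde | O=Cc1cc(OCc2ccccc2)c(OCc2ccccc2)cc1Br | intermediate
5 | [2,6-bis(benzyloxy)-4-(triisopropylsilyloxy)phenyl]lithium | [Li]c1c(OCc2ccccc2)cc(O[Si](C(C)C)(C(C)C)C(C)C)cc1OCc1ccccc1 | intermediate
6 | [2,6-bis(benzyloxy)-4-(triisopropylsilyloxy)phenyl]zinc chloride | Cl[Zn]c1c(OCc2ccccc2)cc(O[Si](C(C)C)(C(C)C)C(C)C)cc1OCc1ccccc1 | intermediate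
7 | 4,5-bis(benzyloxy)-2-[2,6-bis(benzyloxy)-4-(triisopropylsilyloxy)phenyl]benzaldehyde | O=Cc1cc(OCc2ccccc2)c(OCc2ccccc2)cc1-c1c(OCc2ccccc2)cc(O[Si](C(C)C)(C(C)C)C(C)C)cc1OCc1ccccc1 | intermediate
8 | 4,5-bis(benzyloxy)-2-[2,6-bis(benzyloxy)-4-hydroxyphenyl]benzaldehyde | O=Cc1cc(OCc2ccccc2)c(OCc2ccccc2)cc1-c1c(OCc2ccccc2)cc(O)cc1OCc1ccccc1 | intermediate
9 | 3,5-bis(benzyloxy)-4-[4,5-bis(benzyloxy)-2-ethynylphenyl]phenol | C#Cc1cc(OCc2ccccc2)c(OCc2ccccc2)cc1-c1c(OCc2ccccc2)cc(O)cc1OCc1ccccc1 | intermediate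
10 | dilithium salt of 9 (lithium phenoxide and lithium acetylide) | [Li]C#Cc1cc(OCc2ccccc2)c(OCc2ccccc2)cc1-c1c(OCc2ccccc2)cc(O[Li])cc1OCc1ccccc1 | intermediate
11 | {3,5-bis(benzyloxy)-4-[4,5-bis(benzyloxy)-2-(trimethylsilylethynyl)phenyl]phenoxy}trimethylsilane | C[Si](C)(C)C#Cc1cc(OCc2ccccc2)c(OCc2ccccc2)cc1-c1c(OCc2ccccc2)cc(O[Si](C)(C)C)cc1OCc1ccccc1 | intermediate
12 | 3,5-bis(benzyloxy)-4-{4,5-bis(benzyloxy)-2-[(trimethylsilyl)ethynyl]phenyl}phenol | C[Si](C)(C)C#Cc1cc(OCc2ccccc2)c(OCc2ccccc2)cc1-c1c(OCc2ccccc2)cc(O)cc1OCc1ccccc1 | intermediate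
13 | 2-bromo-3,5-bis(benzyloxy)-4-{4,5-bis(benzyloxy)-2-[(trimethylsilyl)ethynyl]phenyl}phenol | Oc1cc(OCc2ccccc2)c(-c2cc(OCc3ccccc3)c(OCc3ccccc3)cc2C#C[Si](C)(C)C)c(OCc2ccccc2)c1Br | intermediate
14 | 4'-(benzyloxy)acetophenone | CC(=O)c1ccc(OCc2ccccc2)cc1 | starting material
15 | ethyl 3-[4-(benzyloxy)phenyl]-3-oxopropanoate | CCOC(=O)CC(=O)c1ccc(OCc2ccccc2)cc1 | intermediate
16 | ethyl (3S)-3-[4-(benzyloxy)phenyl]-3-hydroxypropanoate | CCOC(=O)C[C@H](O)c1ccc(OCc2ccccc2)cc1 | intermediate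
17 | (3S)-3-[4-(benzyloxy)phenyl]-3-hydroxy-N-methoxy-N-methylpropanamide | CON(C)C(=O)C[C@H](O)c1ccc(OCc2ccccc2)cc1 | intermediate
18 | (3R)-3-[4-(benzyloxy)phenyl]-3-(2-bromo-3,5-bis(benzyloxy)-4-{4,5-bis(benzyloxy)-2-[(trimethylsilyl)ethynyl]phenyl}phenoxy)-N-methoxy-N-methylpropanamide | CON(C)C(=O)C[C@H](c1ccc(OCc2ccccc2)cc1)Oc1cc(OCc2ccccc2)c(-c2cc(OCc3ccccc3)c(OCc3ccccc3)cc2C#C[Si](C)(C)C)c(OCc2ccccc2)c1Br | intermediate
19 | aryllithium from 18 (lithium in place of bromine at the future C4a) | CON(C)C(=O)C[C@H](c1ccc(OCc2ccccc2)cc1)Oc1cc(OCc2ccccc2)c(-c2cc(OCc3ccccc3)c(OCc3ccccc3)cc2C#C[Si](C)(C)C)c(OCc2ccccc2)c1[Li] | intermediate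
20 | lithium alkoxide of the (2R)-4-[methoxy(methyl)amino]chroman-4-ol (tetrahedral intermediate, C4 unassigned) | CON(C)C1(O[Li])C[C@H](c2ccc(OCc3ccccc3)cc2)Oc2cc(OCc3ccccc3)c(-c3cc(OCc4ccccc4)c(OCc4ccccc4)cc3C#C[Si](C)(C)C)c(OCc3ccccc3)c21 | intermediate
21 | (2R)-5,7-bis(benzyloxy)-2-[4-(benzyloxy)phenyl]-6-{4,5-bis(benzyloxy)-2-[(trimethylsilyl)ethynyl]phenyl}chroman-4-one | O=C1C[C@H](c2ccc(OCc3ccccc3)cc2)Oc2cc(OCc3ccccc3)c(-c3cc(OCc4ccccc4)c(OCc4ccccc4)cc3C#C[Si](C)(C)C)c(OCc3ccccc3)c21 | intermediate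
22 | (2R)-5,7-bis(benzyloxy)-2-[4-(benzyloxy)phenyl]-6-[4,5-bis(benzyloxy)-2-ethynylphenyl]chroman-4-one | O=C1C[C@H](c2ccc(OCc3ccccc3)cc2)Oc2cc(OCc3ccccc3)c(-c3cc(OCc4ccccc4)c(OCc4ccccc4)cc3C#C)c(OCc3ccccc3)c21 | intermediate
23 | methyl 2,4,6-trihydroxybenzoate | COC(=O)c1c(O)cc(O)cc1O | starting material
24 | methyl 2,4-bis(benzyloxy)-6-hydroxybenzoate | COC(=O)c1c(O)cc(OCc2ccccc2)cc1OCc1ccccc1 | intermediate
25 | 2,4-bis(benzyloxy)-6-hydroxybenzoic acid | OC(=O)c1c(O)cc(OCc2ccccc2)cc1OCc1ccccc1 | intermediate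
26 | tert-butyldimethylsilyl 2,4-bis(benzyloxy)-6-[(tert-butyldimethylsilyl)oxy]benzoate | CC(C)(C)[Si](C)(C)OC(=O)c1c(O[Si](C)(C)C(C)(C)C)cc(OCc2ccccc2)cc1OCc1ccccc1 | intermediate
27 | 2,4-bis(benzyloxy)-6-[(tert-butyldimethylsilyl)oxy]benzoyl chloride | ClC(=O)c1c(O[Si](C)(C)C(C)(C)C)cc(OCc2ccccc2)cc1OCc1ccccc1 | intermediate
28 | (2R)-5,7-bis(benzyloxy)-2-[4-(benzyloxy)phenyl]-6-[4,5-bis(benzyloxy)-2-(3-{2,4-bis(benzyloxy)-6-[(tert-butyldimethylsilyl)oxy]phenyl}-3-oxoprop-1-yn-1-yl)phenyl]chroman-4-one | O=C1C[C@H](c2ccc(OCc3ccccc3)cc2)Oc2cc(OCc3ccccc3)c(-c3cc(OCc4ccccc4)c(OCc4ccccc4)cc3C#CC(=O)c3c(O[Si](C)(C)C(C)(C)C)cc(OCc4ccccc4)cc3OCc3ccccc3)c(OCc3ccccc3)c21 | intermediate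
29 | (2R)-5,7-bis(benzyloxy)-2-[4-(benzyloxy)phenyl]-6-(4,5-bis(benzyloxy)-2-{3-[2,4-bis(benzyloxy)-6-hydroxyphenyl]-3-oxoprop-1-yn-1-yl}phenyl)chroman-4-one | O=C1C[C@H](c2ccc(OCc3ccccc3)cc2)Oc2cc(OCc3ccccc3)c(-c3cc(OCc4ccccc4)c(OCc4ccccc4)cc3C#CC(=O)c3c(O)cc(OCc4ccccc4)cc3OCc3ccccc3)c(OCc3ccccc3)c21 | intermediate
30 | (2R)-5,7-bis(benzyloxy)-2-[4-(benzyloxy)phenyl]-6-{4,5-bis(benzyloxy)-2-[5,7-bis(benzyloxy)-4-oxo-4H-chromen-2-yl]phenyl}chroman-4-one | O=C1C[C@H](c2ccc(OCc3ccccc3)cc2)Oc2cc(OCc3ccccc3)c(-c3cc(OCc4ccccc4)c(OCc4ccccc4)cc3-c3cc(=O)c4c(OCc5ccccc5)cc(OCc5ccccc5)cc4o3)c(OCc3ccccc3)c21 | intermediate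
31 | (2R)-6-[2-(5,7-dihydroxy-4-oxo-4H-chromen-2-yl)-4,5-dihydroxyphenyl]-5,7-dihydroxy-2-(4-hydroxyphenyl)chroman-4-one | O=C1C[C@H](c2ccc(O)cc2)Oc2cc(O)c(-c3cc(O)c(O)cc3-c3cc(=O)c4c(O)cc(O)cc4o3)c(O)c21 | target

**Step count and risks**

Total steps: 20. Longest linear sequence: 12 steps (steps 1, 3, 4, 5, 6, 7, 11, 12, 13, 18, 19, 20).

Steps most likely to fail:

1. Step 12 (key step). Proton transfer from C3 to the aryllithium, or E1cB loss of the phenoxide, may outrun ring closure, and exchange at the doubly flanked bromide may be incomplete. The fallback closes the same C4–C4a bond by electrophilic instead of anionic acylation, using the still unbrominated ring A. It sets out from 12 and 16. Mitsunobu coupling (PPh3, DIAD, toluene) should give ethyl (3R)-3-[4-(benzyloxy)phenyl]-3-(3,5-bis(benzyloxy)-4-{4,5-bis(benzyloxy)-2-[(trimethylsilyl)ethynyl]phenyl}phenoxy)propanoate F1. Mild ester cleavage with Me3SnOH in 1,2-dichloroethane should give the acid F2. 1-Chloro-N,N,2-trimethylpropenylamine should convert it without HCl into the acid chloride F3. Intramolecular Friedel–Crafts acylation at one of the two equivalent ortho positions (SnCl4, 2,6-di-tert-butylpyridine, CH2Cl2, −78 °C, kept aprotic and cold to avoid ionisation at C2) comes back to the route at 21.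

2. Step 11. Ionisation of the 4-benzyloxybenzylic alkoxyphosphonium may compete with SN2 displacement, which would erode the configuration at C2, and elimination to the cinnamamide may also occur. The fallback switches off the para oxygen donor during the substitution. It sets out from 17. Hydrogenolysis (H2, Pd/C, EtOAc) should give (3S)-3-hydroxy-3-(4-hydroxyphenyl)-N-methoxy-N-methylpropanamide F4. Selective acylation of the phenol (allyl chloroformate, K2CO3, acetone, 0 °C) should give the allyl aryl carbonate F5. Mitsunobu coupling with 13 should then proceed with clean inversion to the (R)-ether F6. Deallylation with Pd(PPh3)4 and morpholine should give the phenol F7, and benzylation (BnBr, K2CO3, acetone) comes back to the route at 18.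

3. Step 18. Coupling of the hindered, electron-rich aroyl chloride with the ortho-substituted alkyne may be slower than alkyne homocoupling or loss of the acid chloride, and prolonged contact with the amine may open the flavanone. The fallback is a base-free Stille acylation. It sets out from 22. Stannylation with Bu3SnOMe in toluene at 60 °C should give the alkynyl tributylstannane F8, and coupling with 27 under PdCl2(PPh3)2 catalysis in toluene comes back to the route at 28.

**Further compounds**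

F1 | step 12 | ethyl (3R)-3-[4-(benzyloxy)phenyl]-3-(3,5-bis(benzyloxy)-4-{4,5-bis(benzyloxy)-2-[(trimethylsilyl)ethynyl]phenyl}phenoxy)propanoate | CCOC(=O)C[C@H](c1ccc(OCc2ccccc2)cc1)Oc1cc(OCc2ccccc2)c(-c2cc(OCc3ccccc3)c(OCc3ccccc3)cc2C#C[Si](C)(C)C)c(OCc2ccccc2)c1
F2 | step 12 | (3R)-3-[4-(benzyloxy)phenyl]-3-(3,5-bis(benzyloxy)-4-{4,5-bis(benzyloxy)-2-[(trimethylsilyl)ethynyl]phenyl}phenoxy)propanoic acid | OC(=O)C[C@H](c1ccc(OCc2ccccc2)cc1)Oc1cc(OCc2ccccc2)c(-c2cc(OCc3ccccc3)c(OCc3ccccc3)cc2C#C[Si](C)(C)C)c(OCc2ccccc2)c1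
F3 | step 12 | (3R)-3-[4-(benzyloxy)phenyl]-3-(3,5-bis(benzyloxy)-4-{4,5-bis(benzyloxy)-2-[(trimethylsilyl)ethynyl]phenyl}phenoxy)propanoyl chloride | ClC(=O)C[C@H](c1ccc(OCc2ccccc2)cc1)Oc1cc(OCc2ccccc2)c(-c2cc(OCc3ccccc3)c(OCc3ccccc3)cc2C#C[Si](C)(C)C)c(OCc2ccccc2)c1
F4 | step 11 | (3S)-3-hydroxy-3-(4-hydroxyphenyl)-N-methoxy-N-methylpropanamide | CON(C)C(=O)C[C@H](O)c1ccc(O)cc1
F5 | step 11 | allyl 4-{(1S)-1-hydroxy-3-[methoxy(methyl)amino]-3-oxopropyl}phenyl carbonate | CON(C)C(=O)C[C@H](O)c1ccc(OC(=O)OCC=C)cc1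
F6 | step 11 | allyl 4-{(1R)-1-(2-bromo-3,5-bis(benzyloxy)-4-{4,5-bis(benzyloxy)-2-[(trimethylsilyl)ethynyl]phenyl}phenoxy)-3-[methoxy(methyl)amino]-3-oxopropyl}phenyl carbonate | CON(C)C(=O)C[C@H](c1ccc(OC(=O)OCC=C)cc1)Oc1cc(OCc2ccccc2)c(-c2cc(OCc3ccccc3)c(OCc3ccccc3)cc2C#C[Si](C)(C)C)c(OCc2ccccc2)c1Br
F7 | step 11 | (3R)-3-(2-bromo-3,5-bis(benzyloxy)-4-{4,5-bis(benzyloxy)-2-[(trimethylsilyl)ethynyl]phenyl}phenoxy)-3-(4-hydroxyphenyl)-N-methoxy-N-methylpropanamide | CON(C)C(=O)C[C@H](c1ccc(O)cc1)Oc1cc(OCc2ccccc2)c(-c2cc(OCc3ccccc3)c(OCc3ccccc3)cc2C#C[Si](C)(C)C)c(OCc2ccccc2)c1Br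
F8 | step 18 | (2R)-5,7-bis(benzyloxy)-2-[4-(benzyloxy)phenyl]-6-{4,5-bis(benzyloxy)-2-[(tributylstannyl)ethynyl]phenyl}chroman-4-one | O=C1C[C@H](c2ccc(OCc3ccccc3)cc2)Oc2cc(OCc3ccccc3)c(-c3cc(OCc4ccccc4)c(OCc4ccccc4)cc3C#C[Sn](CCCC)(CCCC)CCCC)c(OCc3ccccc3)c21
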